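## Retrosynthetic overview

1. The target is (3S,4R,3'R,6'R)-β,ε-carotene-3,4,3'-triol (carotenoid numbering; ring A = C1–C6 with the cis-3,4-diol, ring B = C1'–C6' with the 3'-OH). After global desilylation the chain is cut at the C12–C13 single bond. This gives a terminal C16 dienyne (ring A, C7–C12) and a methyl-capped C24 pentaenyne (ring B, C7'–C15', C15–C13, C20). The two are joined on one divalent titanium centre by reductive alkyne–alkyne cross-coupling, which makes the C12–C13 bond and the 11E and 13E alkenes in one operation.
2. Enabling feature: C11=C12–C13(CH3)=C14 is an (E,E)-diene. Its inner atoms carry only H (C12) and CH3 (C13), and its outer atoms C11 and C14 each carry a conjugated polyenyl arm. It therefore maps onto HC≡C– plus CH3–C≡C–, and the arms steer C11 and C14 next to titanium, so that C12 and C13 bond to each other.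
3. Both alkynes grow from C13 methyl ketones by Horner–Wadsworth–Emmons/iBu2AlH homologation: C13→C15→C20→C24 on the ring B side, and C13→C15→C16 (Colvin rearrangement) on the ring A side.
4. Both ketones come from one racemate, made by cytochrome P450 hydroxylation of (±)-α-ionone at C3 (3,6-trans) followed by lipase resolution. The (3R,6R) enantiomer is ring B as it stands. The (3S,6S) enantiomer becomes ring A by hydroxyl-directed epoxidation of C4=C5 and vinylogous E1cB opening, which carries the C3 configuration to C4 and erases C6.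
5. Ring order: no carbocycle is built, because both six-membered rings arrive with α-ionone. The only rings formed are temporary (oxirane in step 11, titanacyclopropene and titanacyclopentadiene in step 17), and all are opened again.

Key step: step 17

Assumption: the lipase is taken to acylate the (3S,6S) enantiomer; if the opposite sense is found, the deacetylation of step 10 moves to the other branch and nothing else changes.

## Route

Step 1
Reactants: 1 (±)-α-ionone
Product: 2 (±)-trans-3-hydroxy-α-ionone (racemate of the (3R,6R) and (3S,6S) enantiomers; OH and side chain on opposite ring faces)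
Conditions: cytochrome P450 monooxygenase (engineered CYP102A1 variant, cell-free extract), NADP+ (cat.), glucose dehydrogenase, D-glucose, air, KH2PO4/K2HPO4 buffer pH 7.5, DMSO (2 vol%), 28 °C
Reagents that add atoms: dioxygen, O=O
Why: Cytochrome P450 C–H hydroxylation (hydrogen abstraction and oxygen rebound at the allylic C3 methylene), a transformation known for α-ionone with bacterial enzymes of this class, should oxidise only C3 and deliver oxygen to the ring face opposite the C6 side chain in both enantiomers, so the enzyme pocket sets the relative 3,6-trans configuration.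

Step 2
Reactants: 2 (±)-trans-3-hydroxy-α-ionone
Product: 3 (3R,6R)-3-hydroxy-α-ionone (unreacted alcohol) together with 4 (3S,6S)-3-acetoxy-α-ionone, separated by chromatography
Conditions: immobilised lipase from Burkholderia cepacia (serine hydrolase), vinyl acetate, MTBE, 30 °C, stopped at half conversion
Reagents that add atoms: vinyl acetate, C=COC(C)=O
Why: In this lipase-catalysed kinetic resolution by irreversible transesterification the enzyme tells the two flanks of the C3 carbinol apart (CH2–C(CH3)2 as the large group, as for related 3-hydroxyionones), so the (3S,6S)-alcohol should be acetylated and the (3R,6R)-alcohol left, which fixes the absolute configuration of C3' and C6' (in 3) and of C3 (in 4) with both enantiomers used.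

Step 3
Reactants: 3 (3R,6R)-3-hydroxy-α-ionone
Product: 5 (3R,6R)-3-(tert-butyldimethylsilyloxy)-α-ionone
Conditions: TBSCl, imidazole, DMF, rt
Reagents that add atoms: tert-butyldimethylsilyl chloride, CC(C)(C)[Si](C)(C)Cl
Why: Standard imidazole-promoted silylation of a secondary allylic alcohol masks the OH against hydride, base and organotitanium reagents without touching a stereocentre.

Step 4
Reactants: 5 (3R,6R)-3-(tert-butyldimethylsilyloxy)-α-ionone; 6 diethyl cyanomethylphosphonate
Product: 7 ring B C15 nitrile, (2E,4E)-5-[(1R,4R)-4-(tert-butyldimethylsilyloxy)-2,6,6-trimethylcyclohex-2-en-1-yl]-3-methylpenta-2,4-dienenitrile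
Conditions: NaH, 6 (slight excess over NaH), THF, 0 °C → rt; chromatography
Reagents that add atoms: none
Why: The Horner–Wadsworth–Emmons olefination of the methyl ketone with a stabilised phosphonate anion should favour the 9'E alkene (the minor 9'Z isomer is removed by chromatography), and leaving no free base keeps the γ-proton at C6' untouched.

Step 5
Reactants: 7 ring B C15 nitrile
Product: 9 ring B C15 aldehyde, (2E,4E)-5-[(1R,4R)-4-(tert-butyldimethylsilyloxy)-2,6,6-trimethylcyclohex-2-en-1-yl]-3-methylpenta-2,4-dienal, via aluminium imine 8 (not isolated)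
Conditions: iBu2AlH, toluene, −78 °C; then H2O/SiO2, Et2O, 0 °C
Reagents that add atoms: water, O
Why: Partial reduction of a nitrile with iBu2AlH stops after one hydride transfer at low temperature, and mild hydrolysis on wet silica should release the dienal without E/Z drift or loss of the silyl ether.

Step 6
Reactants: 9 ring B C15 aldehyde; 10 diethyl (3-cyano-2-methylallyl)phosphonate
Product: 11 ring B C20 nitrile, (2E,4E,6E,8E)-9-[(1R,4R)-4-(tert-butyldimethylsilyloxy)-2,6,6-trimethylcyclohex-2-en-1-yl]-3,7-dimethylnona-2,4,6,8-tetraenenitrile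
Conditions: NaH, 10, THF, 0 °C; then 9, 0 °C → rt; chromatography, dim light
Reagents that add atoms: none
Why: The vinylogous Horner–Wadsworth–Emmons olefination that is standard in retinoid synthesis should form C11'=C12' as the E alkene, the allylic anion equilibrates towards the 13'E form, and the minor 13'Z isomer is separated.

Step 7
Reactants: 11 ring B C20 nitrile
Product: 13 ring B C20 aldehyde, (2E,4E,6E,8E)-9-[(1R,4R)-4-(tert-butyldimethylsilyloxy)-2,6,6-trimethylcyclohex-2-en-1-yl]-3,7-dimethylnona-2,4,6,8-tetraenal, via aluminium imine 12 (not isolated)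
Conditions: iBu2AlH, toluene, −78 °C; then H2O/SiO2, Et2O, 0 °C
Reagents that add atoms: water, O
Why: This is the same nitrile-to-aldehyde partial reduction as in step 5, a reaction routinely used on retinonitriles.

Step 8
Reactants: 14 1-bromobut-2-yne; 15 triethyl phosphite
Product: 16 diethyl but-2-yn-1-ylphosphonate
Conditions: neat, 120 °C, bromoethane distilled off
Reagents that add atoms: none
Why: In the Michaelis–Arbuzov reaction phosphorus attacks the primary propargylic bromide by SN2 and bromide then dealkylates the phosphonium ion, while the internal alkyne disfavours the SN2' path to an allenyl isomer.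

Step 9
Reactants: 13 ring B C20 aldehyde; 16 diethyl but-2-yn-1-ylphosphonate
Product: 17 ring B C24 pentaenyne, tert-butyl{[(1R,4R)-4-[(1E,3E,5E,7E,9E)-3,7-dimethyltrideca-1,3,5,7,9-pentaen-11-yn-1-yl]-3,5,5-trimethylcyclohex-2-en-1-yl]oxy}dimethylsilane
Conditions: 16, LiN(SiMe3)2, THF, −78 °C; then 13, −78 → 0 °C; dim light
Reagents that add atoms: none
Why: The Horner–Wadsworth–Emmons olefination with a propargylic phosphonate, a known route to (E)-enynes, should form C15'=C15 as the E alkene and install the CH3–C≡C terminus (C20, C13, C14) in one step.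

Step 10
Reactants: 4 (3S,6S)-3-acetoxy-α-ionone
Product: 18 (3S,6S)-3-hydroxy-α-ionone
Conditions: K2CO3 (cat.), MeOH, 0 °C → rt
Reagents that add atoms: none
Why: Base-catalysed transesterification cleaves the acyl–oxygen bond, so C3 is retained, and any slight erosion at C6 is harmless because C6 becomes sp2 in step 12.

Step 11
Reactants: 18 (3S,6S)-3-hydroxy-α-ionone
Product: 19 (3S,4S,5R,6S)-4,5-epoxy-3-hydroxy-4,5-dihydro-α-ionone (oxirane cis to the 3-OH, trans to the side chain)
Conditions: mCPBA, CH2Cl2, 0 °C
Reagents that add atoms: 3-chloroperbenzoic acid, OOC(=O)c1cccc(Cl)c1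
Why: In this hydroxyl-directed peracid epoxidation the electron-rich trisubstituted C4=C5 reacts before the enone C7=C8, and the pseudo-equatorial C3–OH hydrogen-bonds the peracid and delivers oxygen to its own face, which is also the face away from the C6 side chain and the axial C1 methyl, so C4 and C5 are set cis to C3–O.

Step 12
Reactants: 19 epoxy alcohol
Product: 20 (3S,4R)-3,4-dihydroxy-β-ionone (cis-diol)
Conditions: NaOMe (cat.), MeOH, 0 °C → rt
Reagents that add atoms: none
Why: In this vinylogous E1cB epoxide opening, the base-induced isomerisation known for α-ionone 4,5-epoxide, methoxide removes the γ-proton at C6, the dienolate expels the C5–O bond and C5=C6 moves into conjugation, while the C4–O bond is never broken, so the new carbinol stays cis to C3–OH, and a Payne shift is excluded because C3–O lies on the same face as the oxirane.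

Step 13
Reactants: 20 (3S,4R)-3,4-dihydroxy-β-ionone
Product: 21 (3S,4R)-3,4-bis(tert-butyldimethylsilyloxy)-β-ionone
Conditions: TBSOTf, 2,6-lutidine, CH2Cl2, −78 → 0 °C
Reagents that add atoms: tert-butyldimethylsilyl triflate, CC(C)(C)[Si](C)(C)OS(=O)(=O)C(F)(F)F
Why: Silylation with the reactive triflate should also cover the hindered allylic C4–OH, the buffered low-temperature conditions avoid ionisation at C4 and enol silylation of the methyl ketone, and fluoride-labile groups are chosen because the final allylic diol does not tolerate acid.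

Step 14
Reactants: 21 bis-silyl ketone; 6 diethyl cyanomethylphosphonate
Product: 22 ring A C15 nitrile, (2E,4E)-5-[(3S,4R)-3,4-bis(tert-butyldimethylsilyloxy)-β-ring]-3-methylpenta-2,4-dienenitrile (carotenoid ring numbering)
Conditions: NaH, 6, THF, 0 °C → rt; chromatography
Reagents that add atoms: none
Why: The Horner–Wadsworth–Emmons olefination, as practised on β-ionone, should favour the 9E alkene, and the minor 9Z isomer is removed by chromatography.

Step 15
Reactants: 22 ring A C15 nitrile
Product: 24 ring A C15 aldehyde, the corresponding (2E,4E)-dienal, via aluminium imine 23 (not isolated)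
Conditions: iBu2AlH, toluene, −78 °C; then H2O/SiO2, Et2O, 0 °C
Reagents that add atoms: water, O
Why: This is the nitrile-to-aldehyde partial reduction as in step 5, and the near-neutral hydrolysis on wet silica protects the ionisable C4 allylic silyl ether.

Step 16
Reactants: 24 ring A C15 aldehyde; 25 (trimethylsilyl)diazomethane
Product: 26 ring A C16 dienyne, (3S,4R)-3,4-bis(tert-butyldimethylsilyloxy)-β-ring bearing a (1E,3E)-3-methylhexa-1,3-dien-5-yn-1-yl chain at C6
Conditions: 25, LiN(iPr)2 (commercial solution), THF, −78 °C; then 24, −78 °C → rt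
Reagents that add atoms: none
Why: In the Colvin rearrangement, 1,2-addition of lithiated (trimethylsilyl)diazomethane, Peterson-type loss of silanolate, loss of N2 and a 1,2-hydride shift of the alkylidene carbene give the terminal alkyne (C12), and the aprotic conditions avoid the conjugate addition of methanol that troubles enals under methanolic alkynylation conditions.

Step 17
Reactants: 17 ring B C24 pentaenyne; 26 ring A C16 dienyne
Product: 29 (3S,4R,3'R,6'R)-3,4,3'-tris(tert-butyldimethylsilyloxy)-β,ε-carotene, via titanacyclopropene 27 (not isolated), via titanacyclopentadiene 28 (not isolated)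
Conditions: 17, Ti(OiPr)4 (1.0 equiv), c-C5H9MgCl (2.0 equiv), Et2O–toluene, −78 → −35 °C; then 26 (0.8 equiv), −35 °C; then H2O, −35 °C → rt; argon, dark
Reagents that add atoms: none
Why: Ti(OiPr)4 and two equivalents of c-C5H9MgCl give (η2-cyclopentene)Ti(OiPr)2, a divalent titanium equivalent that trades its alkene for the single alkyne of 17 to give titanacyclopropene 27, the terminal alkyne of 26 then inserts into the Ti–C13 bond to give titanacyclopentadiene 28, and water cleaves both Ti–C(sp2) bonds with retention to give 29. The closest known reaction type is the titanium alkoxide-mediated reductive cross-coupling of a pre-complexed internal alkyne with a terminal alkyne, an established fragment union for trisubstituted (E,E)-1,3-dienes of the pattern RCH=CH–C(CH3)=CHR', and the tolerance of long polyenes towards low-valent titanium is known from McMurry couplings of polyenals. The only rings closed are temporary, the three-membered titanacycle by ligand exchange and the five-membered one by migratory insertion (formal oxidative cyclisation of two alkynes on one metal), and both are gone after the quench, so no ring of the target is made here. No stereocentre is formed; the two new alkene geometries are dictated by the planar metallacycle, in which Ti and C13 are cis on C11=C12 and Ti and C12 are cis on C13=C14, so that after retentive protonolysis C10 is trans to C13 (11E) and C15 is trans to C12 (13E), while C3, C4, C3' and C6' are remote silyl-protected spectators. The step needs regiocontrol on both alkynes, cross- over homo-coupling and alkyne over alkene chemoselectivity: the conjugating polyenyl arms favour the positions next to titanium (C11, C14) and the small H and CH3 groups the inner positions where the bond forms, full complexation of 17 before 26 is added secures the cross product, and the di- and trisubstituted alkenes of both chains do not displace an alkyne from titanium. In one operation the step thus delivers the C40 skeleton, the last C–C bond and two stereodefined double bonds from two alkynes that need no stereodefined alkenyl halide or alkenylmetal.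

Step 18
Reactants: 29 tris-silyl carotenoid
Product: 30 (3S,4R,3'R,6'R)-β,ε-carotene-3,4,3'-triol (target)
Conditions: Bu4NF, THF, 0 °C → rt, argon, dark; aqueous work-up
Reagents that add atoms: none
Why: Fluoride-induced desilylation cleaves only Si–O bonds under non-acidic conditions, so all four stereocentres, the ionisable C4 allylic alcohol and the all-E polyene should survive.

## Compound list

1 | (±)-α-ionone | CC1=CCCC(C)(C)C1/C=C/C(C)=O | starting material
2 | (±)-trans-3-hydroxy-α-ionone (racemate, both enantiomers written) | CC1=C[C@H](O)CC(C)(C)[C@H]1/C=C/C(C)=O.CC1=C[C@@H](O)CC(C)(C)[C@@H]1/C=C/C(C)=O | intermediate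
3 | (3R,6R)-3-hydroxy-α-ionone | CC1=C[C@H](O)CC(C)(C)[C@H]1/C=C/C(C)=O | intermediate
4 | (3S,6S)-3-acetoxy-α-ionone | CC1=C[C@@H](OC(C)=O)CC(C)(C)[C@@H]1/C=C/C(C)=O | intermediate
5 | (3R,6R)-3-(tert-butyldimethylsilyloxy)-α-ionone | CC1=C[C@H](O[Si](C)(C)C(C)(C)C)CC(C)(C)[C@H]1/C=C/C(C)=O | intermediate
6 | diethyl cyanomethylphosphonate | CCOP(=O)(CC#N)OCC | starting material
7 | ring B C15 nitrile | CC1=C[C@H](O[Si](C)(C)C(C)(C)C)CC(C)(C)[C@H]1/C=C/C(C)=C/C#N | intermediate
8 | N-(diisobutylaluminio)imine of 9 | CC1=C[C@H](O[Si](C)(C)C(C)(C)C)CC(C)(C)[C@H]1/C=C/C(C)=C/C=N[Al](CC(C)C)CC(C)C | intermediate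
9 | ring B C15 aldehyde | CC1=C[C@H](O[Si](C)(C)C(C)(C)C)CC(C)(C)[C@H]1/C=C/C(C)=C/C=O | intermediate
10 | diethyl (3-cyano-2-methylallyl)phosphonate (E form drawn; sold as an E/Z mixture) | CCOP(=O)(C/C(C)=C/C#N)OCC | starting material
11 | ring B C20 nitrile | CC1=C[C@H](O[Si](C)(C)C(C)(C)C)CC(C)(C)[C@H]1/C=C/C(C)=C/C=C/C(C)=C/C#N | intermediate
12 | N-(diisobutylaluminio)imine of 13 | CC1=C[C@H](O[Si](C)(C)C(C)(C)C)CC(C)(C)[C@H]1/C=C/C(C)=C/C=C/C(C)=C/C=N[Al](CC(C)C)CC(C)C | intermediate
13 | ring B C20 aldehyde | CC1=C[C@H](O[Si](C)(C)C(C)(C)C)CC(C)(C)[C@H]1/C=C/C(C)=C/C=C/C(C)=C/C=O | intermediate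
14 | 1-bromobut-2-yne | CC#CCBr | starting material
15 | triethyl phosphite | CCOP(OCC)OCC | starting material
16 | diethyl but-2-yn-1-ylphosphonate | CC#CCP(=O)(OCC)OCC | intermediate
17 | ring B C24 pentaenyne | CC1=C[C@H](O[Si](C)(C)C(C)(C)C)CC(C)(C)[C@H]1/C=C/C(C)=C/C=C/C(C)=C/C=C/C#CC | intermediate
18 | (3S,6S)-3-hydroxy-α-ionone | CC1=C[C@@H](O)CC(C)(C)[C@@H]1/C=C/C(C)=O | intermediate
19 | (3S,4S,5R,6S)-4,5-epoxy-3-hydroxy-4,5-dihydro-α-ionone | C[C@]12O[C@H]1[C@@H](O)CC(C)(C)[C@@H]2/C=C/C(C)=O | intermediate
20 | (3S,4R)-3,4-dihydroxy-β-ionone | CC(=O)/C=C/C1=C(C)[C@@H](O)[C@@H](O)CC1(C)C | intermediate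
21 | (3S,4R)-3,4-bis(tert-butyldimethylsilyloxy)-β-ionone | CC(=O)/C=C/C1=C(C)[C@@H](O[Si](C)(C)C(C)(C)C)[C@@H](O[Si](C)(C)C(C)(C)C)CC1(C)C | intermediate
22 | ring A C15 nitrile | N#C/C=C(C)/C=C/C1=C(C)[C@@H](O[Si](C)(C)C(C)(C)C)[C@@H](O[Si](C)(C)C(C)(C)C)CC1(C)C | intermediate
23 | N-(diisobutylaluminio)imine of 24 | CC(C)C[Al](CC(C)C)N=C/C=C(C)/C=C/C1=C(C)[C@@H](O[Si](C)(C)C(C)(C)C)[C@@H](O[Si](C)(C)C(C)(C)C)CC1(C)C | intermediate
24 | ring A C15 aldehyde | O=C/C=C(C)/C=C/C1=C(C)[C@@H](O[Si](C)(C)C(C)(C)C)[C@@H](O[Si](C)(C)C(C)(C)C)CC1(C)C | intermediate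
25 | (trimethylsilyl)diazomethane | C[Si](C)(C)C=[N+]=[N-] | starting material
26 | ring A C16 dienyne | C#C/C=C(C)/C=C/C1=C(C)[C@@H](O[Si](C)(C)C(C)(C)C)[C@@H](O[Si](C)(C)C(C)(C)C)CC1(C)C | intermediate
27 | titanacyclopropene of 17 (Ti(OiPr)2 on C13 and C14) | CC1=C[C@H](O[Si](C)(C)C(C)(C)C)CC(C)(C)[C@H]1/C=C/C(C)=C/C=C/C(C)=C/C=C/C1=C(C)[Ti]1(OC(C)C)OC(C)C | intermediate
28 | titanacyclopentadiene (ring Ti–C11=C12–C13=C14) | CC1=C[C@H](O[Si](C)(C)C(C)(C)C)CC(C)(C)[C@H]1/C=C/C(C)=C/C=C/C(C)=C/C=C/C1=C(C)C=C(/C=C(C)/C=C/C2=C(C)[C@@H](O[Si](C)(C)C(C)(C)C)[C@@H](O[Si](C)(C)C(C)(C)C)CC2(C)C)[Ti]1(OC(C)C)OC(C)C | intermediate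
29 | (3S,4R,3'R,6'R)-3,4,3'-tris(tert-butyldimethylsilyloxy)-β,ε-carotene | CC1=C[C@H](O[Si](C)(C)C(C)(C)C)CC(C)(C)[C@H]1/C=C/C(C)=C/C=C/C(C)=C/C=C/C=C(C)/C=C/C=C(C)/C=C/C1=C(C)[C@@H](O[Si](C)(C)C(C)(C)C)[C@@H](O[Si](C)(C)C(C)(C)C)CC1(C)C | intermediate
30 | (3S,4R,3'R,6'R)-β,ε-carotene-3,4,3'-triol | CC1=C[C@H](O)CC(C)(C)[C@H]1/C=C/C(C)=C/C=C/C(C)=C/C=C/C=C(C)/C=C/C=C(C)/C=C/C1=C(C)[C@@H](O)[C@@H](O)CC1(C)C | target

## Step count and risks

Total step count: 18.
Longest linear sequence: 11 steps (1, 2, 10, 11, 12, 13, 14, 15, 16, 17, 18). The ring B branch needs 10 steps (1–7, 9, 17, 18), and step 8 is a one-step side branch.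

**Step 17.**
- What may go wrong: complexation of the long pentaenyne may be incomplete. Insertion may start at the wrong terminus of the methyl-capped alkyne. The terminal alkyne may homocouple. The acidic alkyne C–H may protonate the titanacyclopropene.
- Fallback: it sets out from 17 and 26 and comes back at 29. The two alkynes are differentiated by separate hydrometalations instead of being joined on one metal. Hydrozirconation of 17 with a slight excess of Cp2Zr(H)Cl in THF under equilibrating conditions should place zirconium on the less hindered, methyl-bearing C13 by syn addition and give the ring B alkenylzirconocene chloride F1. Iodinolysis with I2 at −78 °C should give the (13E)-alkenyl iodide F2. Hydrozirconation of the terminal alkyne 26 gives the (11E)-alkenylzirconocene chloride F3, and ZnCl2 converts it into the alkenylzinc chloride F4. Negishi coupling of F4 with F2 under Pd(PPh3)4 in THF at rt forms the same C12–C13 bond with retention on both partners and gives 29.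

**Step 2.**
- What may go wrong: the lipase may discriminate poorly between the enantiomers, so that neither the alcohol nor the acetate reaches high enantiomeric purity at half conversion.
- Fallback: it sets out from 2 and comes back at 3 and 18, and step 10 is then not needed. Racemic 2 is esterified with (1S,4R)-camphanic chloride (pyridine, DMAP, CH2Cl2) to the diastereomeric esters (3R,6R)-camphanate F5 and (3S,6S)-camphanate F6. These are separated by fractional crystallisation and chromatography. Each ester is then cleaved with K2CO3 in MeOH, F5 to 3 and F6 to 18.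

**Step 9.**
- What may go wrong: base may isomerise the propargylic phosphonate anion to the allenyl form, and E selectivity at C15'=C15 may be low.
- Fallback: it sets out from 13 and comes back at 17. Takai olefination of 13 (CHI3, CrCl2, THF, 0 °C) should give the (E)-alkenyl iodide F7. Sonogashira coupling of F7 with propyne (PdCl2(PPh3)2, CuI, Et3N, THF, rt) attaches the CH3–C≡C unit with retention of the alkene geometry and gives 17.

## Further compounds

F1 | step 17 | ring B (13E)-alkenylzirconocene chloride | CC1=C[C@H](O[Si](C)(C)C(C)(C)C)CC(C)(C)[C@H]1/C=C/C(C)=C/C=C/C(C)=C/C=C/C=C(C)/[Zr](Cl)(C1C=CC=C1)C1C=CC=C1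
F2 | step 17 | ring B (13E)-alkenyl iodide | CC1=C[C@H](O[Si](C)(C)C(C)(C)C)CC(C)(C)[C@H]1/C=C/C(C)=C/C=C/C(C)=C/C=C/C=C(C)/I
F3 | step 17 | ring A (11E)-alkenylzirconocene chloride | Cl[Zr](C1C=CC=C1)(C1C=CC=C1)/C=C/C=C(C)/C=C/C1=C(C)[C@@H](O[Si](C)(C)C(C)(C)C)[C@@H](O[Si](C)(C)C(C)(C)C)CC1(C)C
F4 | step 17 | ring A (11E)-alkenylzinc chloride | Cl[Zn]/C=C/C=C(C)/C=C/C1=C(C)[C@@H](O[Si](C)(C)C(C)(C)C)[C@@H](O[Si](C)(C)C(C)(C)C)CC1(C)C
F5 | step 2 | (3R,6R)-3-hydroxy-α-ionone (1S,4R)-camphanate | CC1=C[C@H](OC(=O)[C@@]23CC[C@@](C)(C(=O)O2)C3(C)C)CC(C)(C)[C@H]1/C=C/C(C)=O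
F6 | step 2 | (3S,6S)-3-hydroxy-α-ionone (1S,4R)-camphanate | CC1=C[C@@H](OC(=O)[C@@]23CC[C@@](C)(C(=O)O2)C3(C)C)CC(C)(C)[C@@H]1/C=C/C(C)=O
F7 | step 9 | ring B C21 (E)-alkenyl iodide | CC1=C[C@H](O[Si](C)(C)C(C)(C)C)CC(C)(C)[C@H]1/C=C/C(C)=C/C=C/C(C)=C/C=C/I
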